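**Retrosynthetic overview**

1. The acid is taken back to its methyl ester. The side chain is then cut at the C(sp2)–C(sp3) bond between the outer alkene carbon of the 1-en-3-yne and the allylic CH2, giving an (E)-enynyl phenyl sulfone on the intact dioxane and 1-methylcyclooctan-1-ol, to be joined by a ring-opening radical alkenylation.
2. Enabling feature: the chain ends in CH2–(CH2)6–C(=O)CH3, so the allylic CH2 and the ketone carbon are C2 and C1 of a 1-methylcyclooctanol whose C1–C2 ring bond is broken (a temporary eight-membered carbocycle). The alkene is conjugated with the C≡C, so a radical adding at its outer carbon is propargylic and can expel a sulfonyl group.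
3. The enynyl sulfone comes from a Sonogashira coupling of the pent-4-ynyl dioxane with (E)-2-iodovinyl phenyl sulfone.
4. The 1,2-dioxane, the only ring of the target, is closed by peroxy-ketalisation of a δ-hydroperoxy ketone (ketal centre under thermodynamic control). Its C–OO stereocentre comes from an organocatalytic asymmetric β-peroxidation of an enal built from hex-5-ynenitrile, an acetal Grignard reagent and a Wittig reagent.
5. Ring order: the dioxane is closed first (step 7), before any C–C coupling; the cyclooctanol ring is made separately (step 10) and opened in the key step.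

Key step: step 11

Remark: the ketal epimer required by the target (methoxy cis to the acetic acid arm, that is methoxy axial with both carbon substituents equatorial) is taken to be the thermodynamically favoured one, as the anomeric effect in 3-alkoxy-1,2-dioxanes predicts.

**Route**

Step 1
Reactants: 1 hex-5-ynenitrile; 2 [2-(1,3-dioxolan-2-yl)ethyl]magnesium bromide
Product: 5 4-oxonon-8-ynal, via bromomagnesium ketiminate 3 (not isolated), via keto acetal 4 (not isolated)
Conditions: 2 (2.3 equiv), CuBr·SMe2 (5 mol %), THF, 0 °C to rt; then 2 M aq. HCl/THF, rt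
Reagents that add atoms: water (O)
Why: Copper-catalysed Grignard addition to a nitrile stops at the N-magnesio ketimine (one equivalent of 2 being spent on the acetylenic C–H), and the aqueous acid work-up hydrolyses the imine and then the dioxolane to the 1,4-keto aldehyde.

Step 2
Reactants: 5 4-oxonon-8-ynal; 6 (triphenylphosphoranylidene)acetaldehyde
Product: 7 (2E)-6-oxoundec-2-en-10-ynal
Conditions: 6 (1.1 equiv), toluene, 70 °C
Reagents that add atoms: none
Why: Wittig olefination with a stabilised formylmethylene ylide, which reacts with the aldehyde but not with the ketone and is (E)-selective as stabilised ylides are.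

Step 3
Reactants: 8 2,3-dimethylbut-2-ene
Product: 11 2-hydroperoxy-2-methoxypropane, via primary ozonide 9 (not isolated), via acetone O-oxide 10 (not isolated)
Conditions: O3, MeOH/CH2Cl2 (1:4), −78 °C; N2 purge; used as a dried solution
Reagents that add atoms: ozone (O=[O+][O-]); methanol (CO)
Why: Ozonolysis in methanol (Criegee mechanism), in which cycloreversion of the primary ozonide gives acetone and its carbonyl oxide and methanol traps the latter as the α-methoxy hydroperoxide, a hydroperoxide with an acid-labile ketal handle.

Step 4
Reactants: 7 (2E)-6-oxoundec-2-en-10-ynal; 11 2-hydroperoxy-2-methoxypropane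
Product: 12 (3S)-3-[(2-methoxypropan-2-yl)peroxy]-6-oxoundec-10-ynal
Conditions: 11 (1.5 equiv), (R)-2-{bis[3,5-bis(trifluoromethyl)phenyl](trimethylsilyloxy)methyl}pyrrolidine (10 mol %), PhCO2H (10 mol %), toluene, −20 °C
Reagents that add atoms: none
Why: Organocatalytic asymmetric β-peroxidation of an enal by iminium activation (hetero-Michael addition), in which the hydroperoxide adds to the β-carbon of the (E)-s-trans iminium ion on the face anti to the diaryl(silyloxy)methyl group, which for the (R)-catalyst should set the (S)-configured C–OO centre, while the acid co-catalyst protonates the enamine before it can close to an epoxide and the bulky amine leaves the ketone untouched.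

Step 5
Reactants: 12 (3S)-3-[(2-methoxypropan-2-yl)peroxy]-6-oxoundec-10-ynal
Product: 13 (3S)-3-[(2-methoxypropan-2-yl)peroxy]-6-oxoundec-10-ynoic acid
Conditions: NaClO2, NaH2PO4, 2-methylbut-2-ene, t-BuOH/H2O, 0 °C
Reagents that add atoms: sodium chlorite ([Na+].[O-]Cl=O)
Why: Pinnick oxidation, a buffered chlorite oxidation that is selective for the aldehyde and should leave the alkyne, the ketone, the perketal and the non-enolisable β-stereocentre untouched.

Step 6
Reactants: 13 (3S)-3-[(2-methoxypropan-2-yl)peroxy]-6-oxoundec-10-ynoic acid
Product: 14 methyl (3S)-3-[(2-methoxypropan-2-yl)peroxy]-6-oxoundec-10-ynoate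
Conditions: TMSCHN2, MeOH/toluene (1:3), 0 °C
Reagents that add atoms: (trimethylsilyl)diazomethane (C[Si](C)(C)C=[N+]=[N-])
Why: Methyl ester formation with (trimethylsilyl)diazomethane in methanol, a near-neutral O-methylation of the acid that spares the acid-labile perketal and the base-labile β-peroxy carbonyl unit.

Step 7
Reactants: 14 methyl (3S)-3-[(2-methoxypropan-2-yl)peroxy]-6-oxoundec-10-ynoate
Product: 17 methyl 2-[(3S,6R)-6-methoxy-6-(pent-4-yn-1-yl)-1,2-dioxan-3-yl]acetate, via hydroperoxy ketone 15 (not isolated), via peroxy hemiketal 16 (not isolated)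
Conditions: TsOH·H2O (10 mol %), MeOH, 4 Å MS, 0 °C to rt; minor ketal epimer separated and resubmitted
Reagents that add atoms: methanol (CO)
Why: Acid-catalysed transketalisation and peroxy-ketalisation, in which methanolysis frees the hydroperoxide, this adds to the C6 ketone in a 6-exo-trig closure and the hemiketal is exchanged to the methyl ketal, the ketal centre being set under thermodynamic control by reversible ionisation that should funnel the material to the chair with methoxy axial (anomeric effect) and both carbon substituents equatorial, that is (6R) relative to the fixed (3S) centre.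

Step 8
Reactants: 18 sodium benzenesulfinate; 19 acetylene
Product: 21 (E)-[(2-iodoethenyl)sulfonyl]benzene, via benzenesulfonyl iodide 20 (not isolated)
Conditions: I2, EtOAc/H2O, acetylene (1 atm), visible light, rt
Reagents that add atoms: iodine (II)
Why: Iodosulfonylation of an alkyne, in which the sulfonyl iodide formed in the flask adds to acetylene by a radical chain in an anti sense and so gives the (E)-β-iodovinyl sulfone.

Step 9
Reactants: 17 methyl 2-[(3S,6R)-6-methoxy-6-(pent-4-yn-1-yl)-1,2-dioxan-3-yl]acetate; 21 (E)-[(2-iodoethenyl)sulfonyl]benzene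
Product: 22 methyl 2-[(3S,6R)-6-[(6E)-7-(benzenesulfonyl)hept-6-en-4-yn-1-yl]-6-methoxy-1,2-dioxan-3-yl]acetate
Conditions: PdCl2(PPh3)2 (3 mol %), CuI (5 mol %), i-Pr2NEt (2 equiv), THF, 0 °C to rt
Reagents that add atoms: none
Why: Sonogashira coupling, in which oxidative addition of zerovalent palladium into the vinyl C–I bond occurs with retention so that the (E)-geometry of 21 is carried into the enyne, dialkyl peroxides of this kind being expected to tolerate Pd/Cu alkynylation at or below room temperature and the hindered tertiary amine being unable to substitute the β-iodovinyl sulfone.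

Step 10
Reactants: 23 cyclooctanone
Product: 24 1-methylcyclooctan-1-ol
Conditions: MeMgBr, Et2O, 0 °C to rt; then aq. NH4Cl
Reagents that add atoms: methylmagnesium bromide (C[Mg]Br)
Why: Grignard addition to a ketone, which forms the temporary carbocycle with its tertiary carbinol and creates no stereocentre.

Step 11
Reactants: 22 methyl 2-[(3S,6R)-6-[(6E)-7-(benzenesulfonyl)hept-6-en-4-yn-1-yl]-6-methoxy-1,2-dioxan-3-yl]acetate; 24 1-methylcyclooctan-1-ol
Product: 27 methyl 2-[(3S,6R)-6-methoxy-6-[(6E)-15-oxohexadec-6-en-4-yn-1-yl]-1,2-dioxan-3-yl]acetate, via 8-oxononyl radical 25 (not isolated), via propargylic adduct radical 26 (not isolated)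
Conditions: 24 (3 equiv), [Ir(dF(CF3)ppy)2(5,5'-d(CF3)bpy)]PF6 (2 mol %; dF(CF3)ppy = cyclometalated 2-(2,4-difluorophenyl)-5-(trifluoromethyl)pyridine, d(CF3)bpy = bis(trifluoromethyl)-2,2'-bipyridine), 2,4,6-collidine (2 equiv), degassed PhCF3, blue LEDs (450 nm), 25 °C
Reagents that add atoms: none
Why: Proposed new method: proton-coupled electron transfer (PCET) from the tertiary O–H of 24 to the photoexcited iridium complex and collidine should give the 1-methylcyclooctyloxyl radical, whose β-scission of the ring C1–C2 bond, driven by release of the transannular strain of the eight-membered ring and by C=O formation, unveils the methyl ketone and the primary radical 25 in one event; 25 adds to the sulfonyl-bearing alkene carbon of 22 to give the propargylic radical 26, which expels PhSO2•, and reduction of that radical by the reduced photocatalyst closes a redox-neutral cycle. The closest known reaction types are the light-driven PCET ring opening of unstrained tertiary cycloalkanols to distal keto radicals and the alkenylation of alkyl radicals with β-sulfonyl styrenes by addition and β-sulfonyl elimination; new are their combination and a 1-sulfonyl-1-en-3-yne as the acceptor. No ring is closed, the carbocycle of 24 being opened, and no stereocentre is formed, the two dioxane centres being spectators; the (E)-geometry of the new alkene is under thermodynamic control because 26 rotates freely before fragmentation and sulfonyl radical addition is reversible, so that any (Z)-22 formed by sensitisation should converge on the same product. The step needs addition at the carbon that bears sulfur and not at the alkyne or the inner alkene carbon, which the propargylic stabilisation of 26 (the counterpart of the benzylic radical in the styryl sulfone series) should secure, and it needs scission of the ring bond and not loss of methyl or transannular 1,5-hydrogen transfer, which the tertiary carbinol and the strained ring favour. The O–O bond should survive because no low-valent metal is present and dialkyl peroxides resist outer-sphere reduction by the mildly reducing reduced photocatalyst, excess collidine buffers the benzenesulfinic acid so that the perketal is not exposed to acid, and the carboxyl group is carried as the methyl ester because a free carboxylate would be oxidised and decarboxylated under these conditions.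

Step 12
Reactants: 27 methyl 2-[(3S,6R)-6-methoxy-6-[(6E)-15-oxohexadec-6-en-4-yn-1-yl]-1,2-dioxan-3-yl]acetate
Product: 28 2-[(3S,6R)-6-methoxy-6-[(6E)-15-oxohexadec-6-en-4-yn-1-yl]-1,2-dioxan-3-yl]acetic acid
Conditions: LiOH·H2O (3 equiv), THF/H2O (3:1), 0 °C; then 0.5 M HCl to pH 4
Reagents that add atoms: lithium hydroxide ([Li+].[OH-])
Why: Saponification of the methyl ester, in which hydroxide attack on the ester carbonyl at 0 °C should outrun E1cB opening of the β-peroxy ester and neither stereocentre nor the enyne or the methyl ketone is touched.

**Compound list**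

1 | hex-5-ynenitrile | C#CCCCC#N | starting material
2 | [2-(1,3-dioxolan-2-yl)ethyl]magnesium bromide | Br[Mg]CCC1OCCO1 | starting material
3 | bromomagnesium ketiminate: N-(bromomagnesio)imine of 1-(1,3-dioxolan-2-yl)oct-7-yn-3-one, also metalated at the alkyne terminus | Br[Mg]C#CCCCC(CCC1OCCO1)=N[Mg]Br | intermediate
4 | 1-(1,3-dioxolan-2-yl)oct-7-yn-3-one (keto acetal) | C#CCCCC(=O)CCC1OCCO1 | intermediate
5 | 4-oxonon-8-ynal | C#CCCCC(=O)CCC=O | intermediate
6 | (triphenylphosphoranylidene)acetaldehyde | O=CC=P(c1ccccc1)(c1ccccc1)c1ccccc1 | starting material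
7 | (2E)-6-oxoundec-2-en-10-ynal | C#CCCCC(=O)CC/C=C/C=O | intermediate
8 | 2,3-dimethylbut-2-ene | CC(C)=C(C)C | starting material
9 | 4,4,5,5-tetramethyl-1,2,3-trioxolane (primary ozonide) | CC1(C)OOOC1(C)C | intermediate
10 | acetone O-oxide (carbonyl oxide) | CC(C)=[O+][O-] | intermediate
11 | 2-hydroperoxy-2-methoxypropane | COC(C)(C)OO | intermediate
12 | (3S)-3-[(2-methoxypropan-2-yl)peroxy]-6-oxoundec-10-ynal | C#CCCCC(=O)CC[C@@H](CC=O)OOC(C)(C)OC | intermediate
13 | (3S)-3-[(2-methoxypropan-2-yl)peroxy]-6-oxoundec-10-ynoic acid | C#CCCCC(=O)CC[C@@H](CC(=O)O)OOC(C)(C)OC | intermediate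
14 | methyl (3S)-3-[(2-methoxypropan-2-yl)peroxy]-6-oxoundec-10-ynoate | C#CCCCC(=O)CC[C@@H](CC(=O)OC)OOC(C)(C)OC | intermediate
15 | methyl (3S)-3-hydroperoxy-6-oxoundec-10-ynoate (hydroperoxy ketone) | C#CCCCC(=O)CC[C@@H](CC(=O)OC)OO | intermediate
16 | methyl 2-[(3S)-6-hydroxy-6-(pent-4-yn-1-yl)-1,2-dioxan-3-yl]acetate (peroxy hemiketal, both C6 epimers) | OC1(CCCC#C)CC[C@@H](CC(=O)OC)OO1 | intermediate
17 | methyl 2-[(3S,6R)-6-methoxy-6-(pent-4-yn-1-yl)-1,2-dioxan-3-yl]acetate | CO[C@@]1(CCCC#C)CC[C@@H](CC(=O)OC)OO1 | intermediate
18 | sodium benzenesulfinate | [Na+].[O-]S(=O)c1ccccc1 | starting material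
19 | acetylene | C#C | starting material
20 | benzenesulfonyl iodide | O=S(=O)(I)c1ccccc1 | intermediate
21 | (E)-[(2-iodoethenyl)sulfonyl]benzene | I/C=C/S(=O)(=O)c1ccccc1 | intermediate
22 | methyl 2-[(3S,6R)-6-[(6E)-7-(benzenesulfonyl)hept-6-en-4-yn-1-yl]-6-methoxy-1,2-dioxan-3-yl]acetate | CO[C@@]1(CCCC#C/C=C/S(=O)(=O)c2ccccc2)CC[C@@H](CC(=O)OC)OO1 | intermediate
23 | cyclooctanone | O=C1CCCCCCC1 | starting material
24 | 1-methylcyclooctan-1-ol | CC1(O)CCCCCCC1 | intermediate
25 | 8-oxononyl radical | [CH2]CCCCCCC(C)=O | intermediate
26 | propargylic adduct radical: 25 added to the sulfonyl-bearing alkene carbon of 22 | CO[C@@]1(CCCC#C[CH]C(CCCCCCCC(C)=O)S(=O)(=O)c2ccccc2)CC[C@@H](CC(=O)OC)OO1 | intermediate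
27 | methyl 2-[(3S,6R)-6-methoxy-6-[(6E)-15-oxohexadec-6-en-4-yn-1-yl]-1,2-dioxan-3-yl]acetate | CO[C@@]1(CCCC#C/C=C/CCCCCCCC(C)=O)CC[C@@H](CC(=O)OC)OO1 | intermediate
28 | 2-[(3S,6R)-6-methoxy-6-[(6E)-15-oxohexadec-6-en-4-yn-1-yl]-1,2-dioxan-3-yl]acetic acid | CO[C@@]1(CCCC#C/C=C/CCCCCCCC(C)=O)CC[C@@H](CC(=O)O)OO1 | target

**Step count and risks**

Total steps: 12. Longest linear sequence: 9 (steps 1, 2, 4, 5, 6, 7, 9, 11, 12); steps 3, 8 and 10 are one-step branches.

Steps most likely to fail:

1. Step 11 (the proposed new method). What may go wrong:
   - transannular 1,5-hydrogen transfer or loss of methyl competing with ring scission in the oxyl radical;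
   - radical addition at the alkyne or at the inner alkene carbon instead of the sulfonyl-bearing carbon;
   - sensitised E/Z isomerisation of the product or O–O cleavage under irradiation;
   - stalling as the sulfinate by-product quenches the excited catalyst.

   Fallback with known chemistry, forming the neighbouring C(sp)–C(sp2) bond instead: it sets out from 17 and comes back to the route at 27. Commercial dec-9-en-1-ol is converted by Wacker oxidation (PdCl2, CuCl, O2, DMF/H2O) into 10-hydroxydecan-2-one F1. Dess–Martin oxidation gives 9-oxodecanal F2. Aldehyde-selective Takai olefination (CrCl2, CHI3, THF, 0 °C) gives (10E)-11-iodoundec-10-en-2-one F3. Sonogashira coupling of F3 with 17 (PdCl2(PPh3)2, CuI, i-Pr2NH, THF, rt) should then give 27, which enters step 12.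

2. Step 4. What may go wrong: collapse of the β-peroxy enamine to the epoxy aldehyde with loss of the O–O unit, poor facial selectivity, or reversal of the addition on prolonged contact with the amine.

   Fallback: it sets out from 5 and comes back at 17. Horner–Wadsworth–Emmons olefination of 5 (trimethyl phosphonoacetate, LiCl, DBU, MeCN) gives methyl (2E)-6-oxoundec-2-en-10-ynoate F4. Urea–hydrogen peroxide with Sc(OTf)3 in MeOH converts the ketone into the racemic methyl (2E)-6-hydroperoxy-6-methoxyundec-2-en-10-ynoate F5. Et2NH in CF3CH2OH closes the dioxane by intramolecular conjugate addition of the hydroperoxide (6-exo-trig). Equilibration with TsOH in MeOH should converge the ketal epimers on the racemic cis dioxane F6. Preparative HPLC on a chiral stationary phase then delivers 17, at the cost of half the material.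

3. Step 7. What may go wrong: incomplete equilibration at the ketal carbon, opening to the acyclic dimethyl ketal, or acid-induced fragmentation of the hydroperoxide.

   Fallback: it sets out from 14 and comes back at 17. The perketal is cleaved with AcOH/H2O/THF at rt and the cyclic peroxy hemiketal 16 is isolated. Its anomeric hydroxyl, expected to sit axial, is then O-methylated without touching the C–O bond of the ketal carbon (MeOTf, 2,6-di-tert-butylpyridine, CH2Cl2, 0 °C), so that the axial methoxy epimer 17 should result by retention.

Further compounds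
F1 | step 11 | 10-hydroxydecan-2-one | CC(=O)CCCCCCCCO
F2 | step 11 | 9-oxodecanal | CC(=O)CCCCCCCC=O
F3 | step 11 | (10E)-11-iodoundec-10-en-2-one | CC(=O)CCCCCCC/C=C/I
F4 | step 4 | methyl (2E)-6-oxoundec-2-en-10-ynoate | C#CCCCC(=O)CC/C=C/C(=O)OC
F5 | step 4 | methyl (2E)-6-hydroperoxy-6-methoxyundec-2-en-10-ynoate (racemic) | C#CCCCC(OC)(OO)CC/C=C/C(=O)OC
F6 | step 4 | racemic methyl 2-[(3S,6R)-6-methoxy-6-(pent-4-yn-1-yl)-1,2-dioxan-3-yl]acetate (cis, both enantiomers) | CO[C@@]1(CCCC#C)CC[C@@H](CC(=O)OC)OO1.CO[C@]1(CCCC#C)CC[C@H](CC(=O)OC)OO1
F0 | step 7 | none | none
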